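**Retrosynthetic overview**
1. The target is a depside of ring A (5-formyl-2,4-dihydroxy-3,6-dimethylbenzoyl) and ring B (methyl 4-hydroxy-2-methoxy-3,5,6-trimethylbenzoate). The obvious acid-plus-phenol esterification between two di-ortho-substituted partners is not used.
2. Last disconnection: the ring A formyl group, installed by formylation of the only free arene C–H.
3. Key disconnection: ring A is cut across C1–C2 and C5–C6 (retro-Diels–Alder/aromatisation) into an aryl but-2-ynoate and a 1-methoxy-2-methyl-1,3-bis(silyloxy)butadiene. Ring A is therefore grown on an ester bond made early from an unhindered C4 acid.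
4. The but-2-ynoate also protects the 4-oxygen of ring B during 2-O-methylation. Ring B comes from atraric acid, with its C5 methyl added by formylation and hydrogenolysis.
5. Ring order: ring B is bought as an arene; ring A is formed last by [4+2] benzannulation.

Assumption: the target has no stereocentre and no configurationally stable axis, so it is achiral and the single-enantiomer requirement is met without stereocontrol.

**Route**

Step 1
Reactants: 1 methyl 2,4-dihydroxy-3,6-dimethylbenzoate (atraric acid)
Product: 3 methyl 5-formyl-2,4-dihydroxy-3,6-dimethylbenzoate, via alpha-chloro ether 2 (not isolated)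
Conditions: Cl2CHOMe, TiCl4, CH2Cl2, 0 → 23 °C; then ice-cold 1 M HCl
Reagents that add atoms: dichloromethyl methyl ether, COC(Cl)Cl; water, O
Why: Rieche formylation (electrophilic aromatic substitution by the TiCl4-activated chloromethyl oxocarbenium ion) can only occur at C5, the single free ring position, which is ortho to one phenol and para to the other, and the alpha-chloro ether is hydrolysed to the aldehyde on work-up.

Step 2
Reactants: 3 methyl 5-formyl-2,4-dihydroxy-3,6-dimethylbenzoate
Product: 5 methyl 2,4-dihydroxy-3,5,6-trimethylbenzoate, via benzylic alcohol 4 (not isolated)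
Conditions: H2 (1 atm), Pd/C (10 wt% palladium on carbon), AcOH, cat. HCl, 23 °C
Reagents that add atoms: none
Why: Catalytic hydrogenation of the electron-rich ortho-hydroxybenzaldehyde gives the benzylic alcohol, which under acid undergoes benzylic hydrogenolysis through the ortho-quinone methide or benzylic cation to the methyl group while the ester and the arene are untouched.

Step 3
Reactants: 5 methyl 2,4-dihydroxy-3,5,6-trimethylbenzoate; 6 but-2-ynoic acid
Product: 7 methyl 4-(but-2-ynoyloxy)-2-hydroxy-3,5,6-trimethylbenzoate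
Conditions: DCC, DMAP (5 mol%), CH2Cl2, 0 → 23 °C
Reagents that add atoms: none
Why: Steglich esterification acylates only the 4-OH because the 2-OH is locked in a hydrogen bond to the ester carbonyl and is far less nucleophilic, and the small linear C4 acid couples readily even to a phenol flanked by two methyl groups.

Step 4
Reactants: 7 methyl 4-(but-2-ynoyloxy)-2-hydroxy-3,5,6-trimethylbenzoate
Product: 8 methyl 4-(but-2-ynoyloxy)-2-methoxy-3,5,6-trimethylbenzoate
Conditions: MeI (excess), Ag2O, 4 Å molecular sieves, CH2Cl2, 40 °C, dark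
Reagents that add atoms: iodomethane, CI
Why: Purdie-type O-methylation (Williamson alkylation promoted by Ag2O) alkylates the chelated phenol under essentially neutral conditions, which avoids oxa-Michael addition to or acyl transfer from the aryl ynoate that here doubles as the protecting group of the 4-oxygen.

Step 5
Reactants: 9 methyl 2-methyl-3-oxobutanoate
Product: 10 methyl 2-methyl-3-(trimethylsilyloxy)but-2-enoate
Conditions: Me3SiCl, Et3N, hexane, 23 °C
Reagents that add atoms: chlorotrimethylsilane, C[Si](C)(C)Cl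
Why: Silyl enol ether formation by soft enolisation of the beta-keto ester with Et3N and O-silylation gives the 3-silyloxy enoate needed for the following gamma-deprotonation.

Step 6
Reactants: 10 methyl 2-methyl-3-(trimethylsilyloxy)but-2-enoate
Product: 12 1-methoxy-2-methyl-1,3-bis(trimethylsilyloxy)buta-1,3-diene, via lithium dienolate 11 (not isolated)
Conditions: LiN(iPr)2 (commercial solution), THF, −78 °C; then Me3SiCl, −78 → 23 °C
Reagents that add atoms: chlorotrimethylsilane, C[Si](C)(C)Cl
Why: Kinetic gamma-deprotonation at the C4 methyl gives the extended lithium dienolate, which is O-silylated at the ester oxygen (silyl ketene acetal formation) to the Chan-type 1,3-bis(silyloxy)diene.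

Step 7
Reactants: 8 methyl 4-(but-2-ynoyloxy)-2-methoxy-3,5,6-trimethylbenzoate; 12 1-methoxy-2-methyl-1,3-bis(trimethylsilyloxy)buta-1,3-diene
Product: 14 methyl 4-[(2,4-dihydroxy-3,6-dimethylbenzoyl)oxy]-2-methoxy-3,5,6-trimethylbenzoate, via cyclohexadiene cycloadduct 13 (not isolated)
Conditions: 12 (2.5 equiv), toluene, 110 °C, sealed tube; then 1 M HCl, THF, 23 °C
Reagents that add atoms: none
Why: In this regioselective Diels–Alder benzannulation of a 1,1,3-trioxygenated diene with an alkynoate, the nucleophilic CH2 terminus bonds to the beta carbon of the ynoate and the ketene acetal carbon to the alpha carbon, and acid-promoted desilylation with loss of methanol aromatises the 1,4-cyclohexadiene to the 2,4-dihydroxy-3,6-dimethylbenzoate, so the hindered depside ester is never made by acylation and the transient ketal stereocentre disappears.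

Step 8
Reactants: 14 methyl 4-[(2,4-dihydroxy-3,6-dimethylbenzoyl)oxy]-2-methoxy-3,5,6-trimethylbenzoate
Product: 16 methyl 4-[(5-formyl-2,4-dihydroxy-3,6-dimethylbenzoyl)oxy]-2-methoxy-3,5,6-trimethylbenzoate (CNP0316552.0), via alpha-chloro ether 15 (not isolated)
Conditions: Cl2CHOMe, TiCl4, CH2Cl2, −20 → 0 °C; then ice-cold 1 M HCl
Reagents that add atoms: dichloromethyl methyl ether, COC(Cl)Cl; water, O
Why: Rieche formylation (electrophilic aromatic substitution) has a single possible site, C5 of ring A, which is activated by the ortho and para hydroxyls, whereas ring B is fully substituted and the low temperature spares the aryl ester and the methyl ether.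

**Compound list**
1 | methyl 2,4-dihydroxy-3,6-dimethylbenzoate (atraric acid) | COC(=O)c1c(C)cc(O)c(C)c1O | starting material
2 | methyl 5-[chloro(methoxy)methyl]-2,4-dihydroxy-3,6-dimethylbenzoate (racemic) | COC(Cl)c1c(C)c(C(=O)OC)c(O)c(C)c1O | intermediate (not isolated)
3 | methyl 5-formyl-2,4-dihydroxy-3,6-dimethylbenzoate | COC(=O)c1c(C)c(C=O)c(O)c(C)c1O | intermediate
4 | methyl 2,4-dihydroxy-5-(hydroxymethyl)-3,6-dimethylbenzoate | COC(=O)c1c(C)c(CO)c(O)c(C)c1O | intermediate (not isolated)
5 | methyl 2,4-dihydroxy-3,5,6-trimethylbenzoate | COC(=O)c1c(C)c(C)c(O)c(C)c1O | intermediate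
6 | but-2-ynoic acid | CC#CC(=O)O | starting material
7 | methyl 4-(but-2-ynoyloxy)-2-hydroxy-3,5,6-trimethylbenzoate | COC(=O)c1c(C)c(C)c(OC(=O)C#CC)c(C)c1O | intermediate
8 | methyl 4-(but-2-ynoyloxy)-2-methoxy-3,5,6-trimethylbenzoate | COC(=O)c1c(C)c(C)c(OC(=O)C#CC)c(C)c1OC | intermediate
9 | methyl 2-methyl-3-oxobutanoate (racemic, configurationally labile) | COC(=O)C(C)C(C)=O | starting material
10 | methyl 2-methyl-3-(trimethylsilyloxy)but-2-enoate (E/Z mixture, geometry without consequence) | COC(=O)C(C)=C(C)O[Si](C)(C)C | intermediate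
11 | lithium 1-methoxy-2-methyl-3-(trimethylsilyloxy)buta-1,3-dien-1-olate | [Li+].C=C(O[Si](C)(C)C)C(C)=C([O-])OC | intermediate (not isolated)
12 | 1-methoxy-2-methyl-1,3-bis(trimethylsilyloxy)buta-1,3-diene (E/Z mixture, geometry without consequence) | C=C(O[Si](C)(C)C)C(C)=C(OC)O[Si](C)(C)C | intermediate
13 | methyl 4-{[6-methoxy-2,5-dimethyl-4,6-bis(trimethylsilyloxy)cyclohexa-1,4-diene-1-carbonyl]oxy}-2-methoxy-3,5,6-trimethylbenzoate (racemic) | COC(=O)c1c(C)c(C)c(OC(=O)C2=C(C)CC(O[Si](C)(C)C)=C(C)C2(OC)O[Si](C)(C)C)c(C)c1OC | intermediate (not isolated)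
14 | methyl 4-[(2,4-dihydroxy-3,6-dimethylbenzoyl)oxy]-2-methoxy-3,5,6-trimethylbenzoate | COC(=O)c1c(C)c(C)c(OC(=O)c2c(C)cc(O)c(C)c2O)c(C)c1OC | intermediate
15 | methyl 4-({5-[chloro(methoxy)methyl]-2,4-dihydroxy-3,6-dimethylbenzoyl}oxy)-2-methoxy-3,5,6-trimethylbenzoate (racemic) | COC(=O)c1c(C)c(C)c(OC(=O)c2c(C)c(C(Cl)OC)c(O)c(C)c2O)c(C)c1OC | intermediate (not isolated)
16 | methyl 4-[(5-formyl-2,4-dihydroxy-3,6-dimethylbenzoyl)oxy]-2-methoxy-3,5,6-trimethylbenzoate (achiral) | COC(=O)c1c(C)c(C)c(OC(=O)c2c(C)c(C=O)c(O)c(C)c2O)c(C)c1OC | target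

**Totals**
Total step count: 8.
Longest linear sequence: 6 (steps 1, 2, 3, 4, 7, 8). The diene branch (steps 5, 6) joins at step 7.

**Three steps most likely to fail**

Step 7 (Diels–Alder benzannulation). The beta-methyl ynoate may react too slowly for the thermally labile diene. The fallback gives up the ring construction and makes the depside bond by acylation. It sets out from diol 5, with the acyl partner made from 1, and comes back at 14. Atraric acid 1 is dibenzylated (BnBr, K2CO3, DMF, 70 °C) to methyl 2,4-bis(benzyloxy)-3,6-dimethylbenzoate F1. Saponification (KOH, DMSO/H2O, 90 °C, then HCl) gives 2,4-bis(benzyloxy)-3,6-dimethylbenzoic acid F2. The acid is coupled through its mixed anhydride ((CF3CO)2O, toluene, 23 °C) to the unchelated 4-OH of 5, giving methyl 4-{[2,4-bis(benzyloxy)-3,6-dimethylbenzoyl]oxy}-2-hydroxy-3,5,6-trimethylbenzoate F3. The remaining chelated phenol is methylated (MeI, K2CO3, DMF, 50 °C) to methyl 4-{[2,4-bis(benzyloxy)-3,6-dimethylbenzoyl]oxy}-2-methoxy-3,5,6-trimethylbenzoate F4. Hydrogenolysis (H2, Pd/C, EtOAc, 23 °C) then gives 14.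

Step 4 (methylation of the hindered, chelated phenol beside the aryl ynoate). The reaction may be too slow, or the ynoate may suffer. The fallback installs the methyl ether before the ynoate, using a benzyl ether as a separate protecting group. It sets out from 5 and comes back at 8. Diol 5 is benzylated at the unchelated 4-OH (BnBr, K2CO3, acetone, reflux) to methyl 4-(benzyloxy)-2-hydroxy-3,5,6-trimethylbenzoate F5. Methylation (MeI, K2CO3, DMF, 60 °C) gives methyl 4-(benzyloxy)-2-methoxy-3,5,6-trimethylbenzoate F6. Debenzylation (H2, Pd/C, EtOAc, 23 °C) gives methyl 4-hydroxy-2-methoxy-3,5,6-trimethylbenzoate F7. This phenol is esterified with 6 (DCC, DMAP, CH2Cl2, 0 → 23 °C) to give 8.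

Step 8 (Lewis-acid formylation of the finished depside). TiCl4 may cleave the aryl ester or the ortho methyl ether. The fallback brings in the carbon at the alcohol oxidation level without a strong Lewis acid and then oxidises. It sets out from 14 and comes back at 16. Boron-templated ortho-hydroxymethylation of 14 (PhB(OH)2, paraformaldehyde, cat. EtCO2H, toluene, reflux with water removal) gives methyl 4-[(7-hydroxy-5,8-dimethyl-2-phenyl-4H-1,3,2-benzodioxaborine-6-carbonyl)oxy]-2-methoxy-3,5,6-trimethylbenzoate F8, in which the dioxaborine spans the 4-oxygen and C5 of ring A. Exchange with propane-1,3-diol (THF, 23 °C) frees methyl 4-{[2,4-dihydroxy-5-(hydroxymethyl)-3,6-dimethylbenzoyl]oxy}-2-methoxy-3,5,6-trimethylbenzoate F9. Activated MnO2 (CH2Cl2, 23 °C) oxidises the ortho-hydroxybenzylic alcohol to 16.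

**Further compounds**
F1 | step 7 | methyl 2,4-bis(benzyloxy)-3,6-dimethylbenzoate | COC(=O)c1c(C)cc(OCc2ccccc2)c(C)c1OCc3ccccc3
F2 | step 7 | 2,4-bis(benzyloxy)-3,6-dimethylbenzoic acid | OC(=O)c1c(C)cc(OCc2ccccc2)c(C)c1OCc3ccccc3
F3 | step 7 | methyl 4-{[2,4-bis(benzyloxy)-3,6-dimethylbenzoyl]oxy}-2-hydroxy-3,5,6-trimethylbenzoate | COC(=O)c1c(C)c(C)c(OC(=O)c2c(C)cc(OCc3ccccc3)c(C)c2OCc4ccccc4)c(C)c1O
F4 | step 7 | methyl 4-{[2,4-bis(benzyloxy)-3,6-dimethylbenzoyl]oxy}-2-methoxy-3,5,6-trimethylbenzoate | COC(=O)c1c(C)c(C)c(OC(=O)c2c(C)cc(OCc3ccccc3)c(C)c2OCc4ccccc4)c(C)c1OC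
F5 | step 4 | methyl 4-(benzyloxy)-2-hydroxy-3,5,6-trimethylbenzoate | COC(=O)c1c(C)c(C)c(OCc2ccccc2)c(C)c1O
F6 | step 4 | methyl 4-(benzyloxy)-2-methoxy-3,5,6-trimethylbenzoate | COC(=O)c1c(C)c(C)c(OCc2ccccc2)c(C)c1OC
F7 | step 4 | methyl 4-hydroxy-2-methoxy-3,5,6-trimethylbenzoate | COC(=O)c1c(C)c(C)c(O)c(C)c1OC
F8 | step 8 | methyl 4-[(7-hydroxy-5,8-dimethyl-2-phenyl-4H-1,3,2-benzodioxaborine-6-carbonyl)oxy]-2-methoxy-3,5,6-trimethylbenzoate | COC(=O)c1c(C)c(C)c(OC(=O)c2c(C)c3COB(c4ccccc4)Oc3c(C)c2O)c(C)c1OC
F9 | step 8 | methyl 4-{[2,4-dihydroxy-5-(hydroxymethyl)-3,6-dimethylbenzoyl]oxy}-2-methoxy-3,5,6-trimethylbenzoate | COC(=O)c1c(C)c(C)c(OC(=O)c2c(C)c(CO)c(O)c(C)c2O)c(C)c1OC
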